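(Readings and results were computed for an exercise.)

The charge of the delta run is 0.500 of the zeta charge in Xa and 0.833 of it in Xb, at the same Xc.

| flask | Xa | Xb | Xc | time |
|---|---|---|---|---|
| zeta | 150 mM | 450 mM | 15.0 mM |  |
| delta | 75.0 mM | 375 mM | 15.0 mM |  |
| gamma | 150 mM | 230 mM | 15.0 mM |  |
| alpha | 150 mM | 450 mM | 30.0 mM |  |
| beta | 450 mM | 230 mM | 15.0 mM | 39 min |

| zeta run: time / min | zeta run: [Xp] / mM | delta run: time / min | delta run: [Xp] / mM | gamma run: time / min | gamma run: [Xp] / mM | alpha run: time / min | alpha run: [Xp] / mM |
|---|---|---|---|---|---|---|---|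
| 3.0 | 14.1 | 3.0 | 5.9 | 3.0 | 8.4 | 3.0 | 21.2 |
| 9.0 | 37.3 | 9.0 | 15.7 | 9.0 | 19.8 | 9.0 | 48.9 |
| 17 | 61.5 | 17 | 27.7 | 17 | 34.3 | 17 | 78.9 |
| 27 | 83.5 | 27 | 37.8 | 27 | 49.9 | 27 | 102.1 |
| 39 | 101.0 | 39 | 47.7 | 39 | 64.8 | 39 | 118.3 |

(each reading ± 0.8 mM)

- Overall: Xa + Xb -> Xp, with Xc as catalyst.
- Constant volume, constant temperature.
- "The second partner" is Xb.
- An order is taken over about fifteen percent of the charge, up and down.

1. how the opening rate goes with [Xb] round the charge of the zeta run: the exponent of the rate at two percent of Xa gone to Xp
2. how the opening rate goes with [Xa] round the charge of the zeta run: the exponent of the rate at two percent of Xa gone to Xp (one fixed amount of Xp, the same in the runs compared)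
3. the delta run starts with 75.0 mM less of Xa and of Xb than the zeta run, and with no Xp. Compared where both hold the same amount of Xa, once fifteen percent of what the delta run was charged with has turned into Xp, is the delta run faster, slower or alike (within a tenth)?
4. Xp in the beta run at 39 min, as a share of the Xa charged

Two readings seem not to go together. At 3.0 min the delta run has made 0.418 of the Xp of the zeta run, yet at 39 min it has turned 63.6% of its Xa against 67.3% in the zeta run.

Shares of the charge clear this up, reckoned at both ends. Read from the 3.0 min readings, the share of Xa turned per minute in the delta run is 0.837 of that in the zeta run, close to the Xb ratio of 0.833. So the opening readings fit each Xa turning in step with the Xb around it. At the late end Xb stands above Xa in the delta run and in the zeta run, an approach to the pseudo-first-order regime, and by 39 min the Xb ratio of the two runs has risen to 0.938.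

The join is the integrated rate law. Xa and Xb fall by equal amounts, so their gap stays fixed, and for a rate proportional to Xa times Xb the logarithm of Xb/Xa, taken relative to its charged value, grows evenly with time. Per minute and per 150 mM of gap, the last zeta reading gives 0.0111 min⁻¹: the pairing constant, a second-order constant in fraction form, at 15.0 mM of Xc. The delta run has the same gap of 300 mM and reads 0.0112 min⁻¹, and its share of Xa turned reads 0.945 of the zeta share at 39 min.

My reckoning therefore takes both orders as 1 and calls the delta run alike. In the beta run Xb is the limiting reagent, and the zeta value of the constant gives an Xa/Xb ratio at 39 min of 3.69. That means 148 mM of Xp, or 32.9% of the Xa charged.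

The forecast, judging that “the reaction looks first order in each”, gave 1, 1, alike and 32.8%. The flask gives 1.0, 1.0, alike with a ratio of 1.0, and 33.1%.

    2 Xc ⇌ Xc2, settled at all times (81.50 M⁻¹)
    Xc + Xa + Xb → Xp + Xc (8.700 M⁻² min⁻¹)
    Xa + Xb → Xp (0.01362 M⁻¹ min⁻¹)

Through the beta run the step through Xc and the bare step ran side by side on the same Xa and Xb, with free Xc at 7.00 mM of the 15.0 mM charged and the rest held as Xc2. Read back from 33.1%, the beta run gives a pairing constant of 0.0112 min⁻¹. The alpha run, with twice the Xc, reads 0.0160 min⁻¹, which is 1.44 times the zeta value, with free Xc at 10.8 mM.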